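**Strategy**

The 33-membered lactone is cut at C3–C4. The C1(=O)–C2–C3 propanoate segment of the ring is read as a masked acrylate, and C4, the first carbon of the unbranched C4–C32 polymethylene chain, as a primary alkyl radical. A tin-hydride-mediated 33-endo-trig Giese-type radical macrocyclisation of 29-iodononacosyl acrylate forms the C(sp3)–C(sp3) bond, closes the ring and delivers the saturated lactone directly, with no post-cyclisation adjustment. The precursor is the acrylate of a C29 α,ω-iodo alcohol, whose chain is assembled in one step by a twofold copper-catalysed Grignard coupling (C12 + C5 + C12).

Key step: step 4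

Remark on the chemistry: the target (oxacyclotritriacontan-2-one, dotriacontan-32-olide, C32H62O2) has no stereocentre and no stereogenic double bond, so it is achiral and no stereocontrol is required.

**Route**

Step 1
Reactants: 1 12-bromododecan-1-ol (2.4 equiv); 2 pentane-1,5-diylbis(magnesium bromide) (1.0 equiv, commercial 0.5 M solution in THF)
Product: 4 nonacosane-1,29-diol, via chloromagnesium 12-bromododecan-1-olate 3 (not isolated)
Conditions: MeMgCl (1.0 equiv per OH), THF, −20 °C; then Li2CuCl4 (5 mol %), slow addition of 2, THF/NMP, −20 °C → rt; 1 M HCl work-up; recrystallisation from hot toluene
Reagents that add atoms: methylmagnesium chloride, C[Mg]Cl (supplies the MgCl of intermediate 3 only; none of its atoms remain in 4)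
Why: Kochi coupling (copper-catalysed C(sp3)–C(sp3) Grignard cross-coupling) of a primary di-Grignard reagent with two primary alkyl bromides should join C12 + C5 + C12 in one operation, because the hydroxyl group, masked beforehand as its halomagnesium alkoxide, is inert to the Grignard reagent and only the primary bromide is displaced.

Step 2
Reactants: 4 nonacosane-1,29-diol
Product: 5 29-iodononacosan-1-ol
Conditions: PPh3 (1.0 equiv), I2 (1.0 equiv), imidazole (1.2 equiv), THF, 45 °C; chromatography, unreacted diol recycled
Reagents that add atoms: iodine, II
Why: Appel-type iodination (Garegg–Samuelsson conditions) converts a primary alcohol into the iodide by SN2 displacement of an alkoxyphosphonium ion, and since the two hydroxyls lie 29 carbons apart and react independently, one equivalent of reagent should give the mono-iodide as the main product of a statistical desymmetrisation, separable from diol and di-iodide by polarity.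

Step 3
Reactants: 5 29-iodononacosan-1-ol; 6 acryloyl chloride (1.3 equiv)
Product: 7 29-iodononacosyl prop-2-enoate
Conditions: i-Pr2NEt (1.5 equiv), BHT (cat.), CH2Cl2, 0 °C → rt
Reagents that add atoms: none
Why: O-acylation of the primary alcohol by the acid chloride (esterification by nucleophilic acyl substitution) should be fast at 0 °C, while the hindered base avoids quaternisation by the primary iodide and BHT suppresses acrylate polymerisation.

Step 4
Reactants: 7 29-iodononacosyl prop-2-enoate
Product: 8 oxacyclotritriacontan-2-one (dotriacontan-32-olide, the target)
Conditions: 7 (about 1 mM) in PhH at reflux; Bu3SnH (1.3 equiv) and AIBN (0.2 equiv) in PhH added by syringe pump over 12 h; aq. KF work-up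
Reagents that add atoms: none
Why: Bu3Sn• abstracts iodine from C4 of 7 to give a nucleophilic primary alkyl radical, which adds to the unsubstituted β-carbon (C3) of the electron-poor acrylate, and the resulting C2 α-ester radical takes hydrogen from Bu3SnH and propagates the chain, so the saturated lactone forms directly. The closest known reaction type is the Giese radical conjugate addition in its intramolecular, macrocyclising form, as established for ω-iodoalkyl acrylates under tin hydride conditions. The one ring formed, the 33-membered oxacycle, is closed in the 33-endo-trig mode. No stereocentre is created, so no controlling element is needed. The step needs regioselectivity for C3 over C2, which the polar and steric bias of the acrylate secures because its terminal CH2 is the only position matched to a nucleophilic radical, and it needs ring closure to outrun premature reduction of the open-chain radical and intermolecular addition, which the high dilution and the low stationary tin hydride concentration from syringe-pump addition secure. The unsubstituted, strain-free polymethylene chain imposes no transannular penalty, and iodine abstraction is near diffusion-controlled, so the chain should propagate even at this dilution.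

**Compound list**

1 | 12-bromododecan-1-ol | OCCCCCCCCCCCCBr | starting material
2 | pentane-1,5-diylbis(magnesium bromide) | Br[Mg]CCCCC[Mg]Br | starting material
3 | chloromagnesium 12-bromododecan-1-olate | Cl[Mg]OCCCCCCCCCCCCBr | intermediate (formed in the flask, not isolated)
4 | nonacosane-1,29-diol | OCCCCCCCCCCCCCCCCCCCCCCCCCCCCCO | intermediate
5 | 29-iodononacosan-1-ol | OCCCCCCCCCCCCCCCCCCCCCCCCCCCCCI | intermediate
6 | acryloyl chloride (prop-2-enoyl chloride) | C=CC(=O)Cl | starting material
7 | 29-iodononacosyl prop-2-enoate | C=CC(=O)OCCCCCCCCCCCCCCCCCCCCCCCCCCCCCI | intermediate
8 | oxacyclotritriacontan-2-one (dotriacontan-32-olide, CNP0285448.0) | O=C1CCCCCCCCCCCCCCCCCCCCCCCCCCCCCCCO1 | target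

**Step count and risks**

Total step count: 4. Longest linear sequence: 4 steps (1 → 4 → 5 → 7 → 8).

Steps most likely to fail:

1. Step 4 (key macrocyclisation). The open-chain radical may take hydrogen from the tin hydride before the 33-membered ring closes, or add intermolecularly to give oligomers. The fallback makes the C3–C4 bond intermolecularly and closes the ring at the acyl C1–O bond instead. It sets out from 5. Giese addition of the radical from 5 to excess methyl acrylate (Bu3SnH, AIBN, PhH, reflux) should give methyl 32-hydroxydotriacontanoate F1. Saponification (LiOH, THF/H2O, 60 °C) should give 32-hydroxydotriacontanoic acid F2. Yamaguchi macrolactonisation (2,4,6-trichlorobenzoyl chloride, Et3N, THF; slow addition to DMAP in refluxing toluene at high dilution) comes back to the route at 8.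

2. Step 1 (twofold coupling). The second coupling of the di-Grignard reagent may stall at the aggregated, sparingly soluble halomagnesium alkoxide, with protonation or homocoupling of the organomagnesium, so that mono-coupled alcohol contaminates the diol. The fallback uses covalent protection and reversed polarity and sets out from 1. Dihydropyran with PPTS in CH2Cl2 should give 2-[(12-bromododecyl)oxy]oxane F3 (racemic at the acetal carbon, inconsequential). Magnesium in THF should give {12-[(oxan-2-yl)oxy]dodecyl}magnesium bromide F4. Coupling of F4 (2.3 equiv) with 1,5-dibromopentane (Li2CuCl4 cat., THF, −10 °C → rt) should give 2,2'-[nonacosane-1,29-diylbis(oxy)]bis(oxane) F5. Acetal methanolysis (PPTS, MeOH/THF, 50 °C) comes back to the route at 4.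

3. Step 2 (mono-iodination). The statistical reaction may over-run to the di-iodide while poorly soluble diol remains, giving a broad mixture and losses on separation. The fallback replaces it with a phase-controlled monobromination followed by halide exchange and sets out from 4. Aqueous 48% HBr in refluxing toluene should give 29-bromononacosan-1-ol F6 with mono-selectivity above the statistical level, because the bromo alcohol is withdrawn into the organic phase. Finkelstein exchange (NaI, butanone, reflux) comes back to the route at 5.

**Further compounds**

F1 | step 4 | methyl 32-hydroxydotriacontanoate | COC(=O)CCCCCCCCCCCCCCCCCCCCCCCCCCCCCCCO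
F2 | step 4 | 32-hydroxydotriacontanoic acid | OC(=O)CCCCCCCCCCCCCCCCCCCCCCCCCCCCCCCO
F3 | step 1 | 2-[(12-bromododecyl)oxy]oxane | BrCCCCCCCCCCCCOC1CCCCO1
F4 | step 1 | {12-[(oxan-2-yl)oxy]dodecyl}magnesium bromide | Br[Mg]CCCCCCCCCCCCOC1CCCCO1
F5 | step 1 | 2,2'-[nonacosane-1,29-diylbis(oxy)]bis(oxane) | O1CCCCC1OCCCCCCCCCCCCCCCCCCCCCCCCCCCCCOC1CCCCO1
F6 | step 2 | 29-bromononacosan-1-ol | OCCCCCCCCCCCCCCCCCCCCCCCCCCCCCBr
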